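**Retrosynthetic overview**
1. Feature: C4 of the upper chroman is a doubly benzylic methine. Its aryl substituent (linking ring E) has OMe ortho and an oxygen para to the point of attachment, and the resorcinol-type benzo ring A is joined to C4 through O1–C2–C3. C4 is therefore a latent, strongly stabilised cation within reach of ring A.
2. Target 34 ⇐ tetrabenzyl ether 33 ⇐ acyclic carbinol 32 by cationic Friedel–Crafts formation of C4–C4a; this closes pyran ring C last and sets C4 trans to C3.
3. 32 ⇐ diol 30 + 3-(benzyloxy)phenol 31 (Mitsunobu at the primary hydroxyl) ⇐ Evans syn-aldol of (S)-imide 27 with aldehyde 19 (sets upper C3), then LiBH4.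
4. 19 ⇐ bromochroman 17 ⇐ Evans alkylation of (R)-imide 8 with benzylic bromide 12 (sets lower C3), LiBH4, MOM removal, Mitsunobu closure of the lower pyran ring (formed first).
5. Arylacetic acids 5 and 24 ⇐ salicylaldehydes 1 and 20 by O-benzylation and a Wittig/hydrolysis/Pinnick one-carbon homologation.

Key step: step 22

Remark: the carbinol carbon of 29, 30 and 32 is drawn as the syn-aldol epimer, but its configuration is immaterial because it is erased on ionisation. The two auxiliaries have opposite configuration because chelated enolate alkylation and the dipole-opposed boron aldol expose opposite enolate faces.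

**Route**

Step 1
Reactants: 1 5-bromo-2-hydroxy-4-methoxybenzaldehyde
Product: 2 2-(benzyloxy)-5-bromo-4-methoxybenzaldehyde
Conditions: BnBr, K2CO3, DMF, 60 °C
Reagents that add atoms: benzyl bromide, BrCc1ccccc1
Why: Williamson O-alkylation of the phenoxide is routine and the hydrogen-bonded ortho-hydroxyl of a salicylaldehyde benzylates cleanly on warming.

Step 2
Reactants: 2 2-(benzyloxy)-5-bromo-4-methoxybenzaldehyde
Product: 3 1-(benzyloxy)-4-bromo-5-methoxy-2-(2-methoxyethenyl)benzene (E/Z mixture)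
Conditions: MeOCH2PPh3Cl, KOtBu, THF, 0 °C → rt
Reagents that add atoms: (methoxymethyl)triphenylphosphonium chloride, COC[P+](c1ccccc1)(c1ccccc1)c1ccccc1.[Cl-]
Why: Wittig olefination with the non-stabilised methoxymethylene ylide adds the one extra carbon as an enol ether, whose geometry is irrelevant.

Step 3
Reactants: 3 1-(benzyloxy)-4-bromo-5-methoxy-2-(2-methoxyethenyl)benzene
Product: 4 [2-(benzyloxy)-5-bromo-4-methoxyphenyl]acetaldehyde
Conditions: 2 M HCl, THF, 50 °C; used at once
Reagents that add atoms: water, O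
Why: Acid-catalysed enol ether hydrolysis (C-protonation, hemiacetal collapse) unmasks the arylacetaldehyde while the aryl bromide and benzyl ether are inert.

Step 4
Reactants: 4 [2-(benzyloxy)-5-bromo-4-methoxyphenyl]acetaldehyde
Product: 5 [2-(benzyloxy)-5-bromo-4-methoxyphenyl]acetic acid
Conditions: NaClO2, NaH2PO4, 2-methyl-2-butene, t-BuOH/H2O, 0 °C → rt
Reagents that add atoms: sodium chlorite, [Na+].[O-]Cl=O
Why: Pinnick oxidation converts the aldehyde to the acid, and the alkene scavenger removes hypochlorite before it can chlorinate the electron-rich ring.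

Step 5
Reactants: 5 [2-(benzyloxy)-5-bromo-4-methoxyphenyl]acetic acid; 6 (R)-4-benzyl-2-oxazolidinone
Product: 8 (4R)-4-benzyl-3-{[2-(benzyloxy)-5-bromo-4-methoxyphenyl]acetyl}-1,3-oxazolidin-2-one, via mixed pivalic anhydride 7 (not isolated)
Conditions: t-BuCOCl, Et3N, THF, −20 °C; then LiCl, 6, −20 °C → rt
Reagents that add atoms: none
Why: N-acylation of the oxazolidinone through the mixed pivalic anhydride is the standard entry to arylacetyl imides, with attack at the less hindered arylacetyl carbonyl.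

Step 6
Reactants: 9 4-(benzyloxy)-2-hydroxybenzaldehyde
Product: 10 4-(benzyloxy)-2-(methoxymethoxy)benzaldehyde
Conditions: MOMCl, i-Pr2NEt, CH2Cl2, 0 °C → reflux
Reagents that add atoms: chloromethyl methyl ether, COCCl
Why: O-alkylation of the phenol with the α-chloro ether gives an acetal protecting group that is orthogonal to the benzyl ethers.

Step 7
Reactants: 10 4-(benzyloxy)-2-(methoxymethoxy)benzaldehyde
Product: 11 [4-(benzyloxy)-2-(methoxymethoxy)phenyl]methanol
Conditions: NaBH4, MeOH/THF, 0 °C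
Reagents that add atoms: none
Why: Borohydride reduction of an aromatic aldehyde to the benzylic alcohol is routine and leaves the acetal and ethers untouched.

Step 8
Reactants: 11 [4-(benzyloxy)-2-(methoxymethoxy)phenyl]methanol
Product: 12 4-(benzyloxy)-1-(bromomethyl)-2-(methoxymethoxy)benzene
Conditions: CBr4, PPh3, CH2Cl2, 0 °C; short silica pad, used at once
Reagents that add atoms: carbon tetrabromide, BrC(Br)(Br)Br
Why: Appel bromination works under neutral conditions that spare the MOM acetal, and the labile electron-rich benzylic bromide is not stored.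

Step 9
Reactants: 8 (4R)-4-benzyl-3-{[2-(benzyloxy)-5-bromo-4-methoxyphenyl]acetyl}-1,3-oxazolidin-2-one; 12 4-(benzyloxy)-1-(bromomethyl)-2-(methoxymethoxy)benzene
Product: 14 (4R)-4-benzyl-3-{(2R)-3-[4-(benzyloxy)-2-(methoxymethoxy)phenyl]-2-[2-(benzyloxy)-5-bromo-4-methoxyphenyl]propanoyl}-1,3-oxazolidin-2-one, via sodium enolate 13 (not isolated)
Conditions: NaN(SiMe3)2, THF, −78 °C; then 12, −78 → −40 °C
Reagents that add atoms: none
Why: Evans asymmetric alkylation: the chelated (Z)-sodium enolate is benzylated on the face opposite the auxiliary benzyl group, so the (R)-auxiliary delivers the (2R) centre that becomes C3 of the lower chroman.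

Step 10
Reactants: 14 the alkylated imide
Product: 15 (2R)-3-[4-(benzyloxy)-2-(methoxymethoxy)phenyl]-2-[2-(benzyloxy)-5-bromo-4-methoxyphenyl]propan-1-ol
Conditions: LiBH4, MeOH (1 equiv), THF, 0 °C
Reagents that add atoms: none
Why: Reductive cleavage of the exocyclic imide carbonyl by LiBH4 gives the primary alcohol and returns auxiliary 6 without touching the α-centre or the aryl bromide.

Step 11
Reactants: 15 the MOM-protected primary alcohol
Product: 16 5-(benzyloxy)-2-{(2R)-2-[2-(benzyloxy)-5-bromo-4-methoxyphenyl]-3-hydroxypropyl}phenol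
Conditions: HCl (cat.), MeOH/THF, 50 °C
Reagents that add atoms: none
Why: Acid-catalysed acetal exchange transfers the methoxymethyl group to methanol and frees the phenol, while benzyl ethers, aryl bromide and the primary alcohol are stable.

Step 12
Reactants: 16 the phenol alcohol
Product: 17 (3R)-7-(benzyloxy)-3-[2-(benzyloxy)-5-bromo-4-methoxyphenyl]chromane
Conditions: PPh3, DIAD, THF, 0 °C → rt
Reagents that add atoms: none
Why: Intramolecular Mitsunobu etherification (phenol onto the activated primary alcohol, 6-exo-tet) closes the lower pyran ring without involving the stereocentre.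

Step 13
Reactants: 17 the bromochroman
Product: 19 4-(benzyloxy)-5-[(3R)-7-(benzyloxy)chroman-3-yl]-2-methoxybenzaldehyde, via aryllithium 18 (not isolated)
Conditions: n-BuLi, THF, −78 °C; then DMF, −78 → 0 °C; 1 M HCl
Reagents that add atoms: N,N-dimethylformamide, CN(C)C=O
Why: Bromine–lithium exchange at −78 °C outpaces benzylic deprotonation, and formylation of the methoxy-flanked aryllithium with DMF gives the aldehyde at the bromine-bearing carbon only.

Step 14
Reactants: 20 2-hydroxy-4,5-dimethoxybenzaldehyde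
Product: 21 2-(benzyloxy)-4,5-dimethoxybenzaldehyde
Conditions: BnBr, K2CO3, DMF, 60 °C
Reagents that add atoms: benzyl bromide, BrCc1ccccc1
Why: Williamson O-benzylation of the salicylaldehyde phenoxide, as in step 1.

Step 15
Reactants: 21 2-(benzyloxy)-4,5-dimethoxybenzaldehyde
Product: 22 1-(benzyloxy)-4,5-dimethoxy-2-(2-methoxyethenyl)benzene (E/Z mixture)
Conditions: MeOCH2PPh3Cl, KOtBu, THF, 0 °C → rt
Reagents that add atoms: (methoxymethyl)triphenylphosphonium chloride, COC[P+](c1ccccc1)(c1ccccc1)c1ccccc1.[Cl-]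
Why: Wittig methoxymethylenation supplies the homologating carbon as an enol ether, as in step 2.

Step 16
Reactants: 22 the enol ether
Product: 23 [2-(benzyloxy)-4,5-dimethoxyphenyl]acetaldehyde
Conditions: 2 M HCl, THF, 50 °C; used at once
Reagents that add atoms: water, O
Why: Acid-catalysed enol ether hydrolysis gives the arylacetaldehyde, which is oxidised directly to avoid self-aldol condensation.

Step 17
Reactants: 23 [2-(benzyloxy)-4,5-dimethoxyphenyl]acetaldehyde
Product: 24 [2-(benzyloxy)-4,5-dimethoxyphenyl]acetic acid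
Conditions: NaClO2, NaH2PO4, 2-methyl-2-butene, t-BuOH/H2O, 0 °C → rt
Reagents that add atoms: sodium chlorite, [Na+].[O-]Cl=O
Why: Pinnick oxidation with a hypochlorite scavenger is selective for the aldehyde in the presence of the electron-rich trialkoxyarene.

Step 18
Reactants: 24 [2-(benzyloxy)-4,5-dimethoxyphenyl]acetic acid; 25 (S)-4-benzyl-2-oxazolidinone
Product: 27 (4S)-4-benzyl-3-{[2-(benzyloxy)-4,5-dimethoxyphenyl]acetyl}-1,3-oxazolidin-2-one, via mixed pivalic anhydride 26 (not isolated)
Conditions: t-BuCOCl, Et3N, THF, −20 °C; then LiCl, 25, −20 °C → rt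
Reagents that add atoms: none
Why: Mixed-anhydride N-acylation of the oxazolidinone, as in step 5.

Step 19
Reactants: 27 the (S)-arylacetyl imide; 19 4-(benzyloxy)-5-[(3R)-7-(benzyloxy)chroman-3-yl]-2-methoxybenzaldehyde
Product: 29 (4S)-4-benzyl-3-{(2S,3S)-3-{4-(benzyloxy)-5-[(3R)-7-(benzyloxy)chroman-3-yl]-2-methoxyphenyl}-2-[2-(benzyloxy)-4,5-dimethoxyphenyl]-3-hydroxypropanoyl}-1,3-oxazolidin-2-one, via dibutylboron enolate 28 (not isolated)
Conditions: n-Bu2BOSO2CF3, i-Pr2NEt, CH2Cl2, −78 → 0 °C; then 19, −78 → 0 °C; pH 7 buffer, MeOH, H2O2, 0 °C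
Reagents that add atoms: none
Why: Evans syn-aldol: the (Z)-boron enolate adds through a Zimmerman–Traxler chair on the face remote from the auxiliary benzyl group (carbonyl dipoles opposed), which fixes the α-carbon, the future upper C3, in the required sense, while the syn carbinol centre formed with it is erased later.

Step 20
Reactants: 29 the syn-aldol adduct
Product: 30 (1S,2R)-1-{4-(benzyloxy)-5-[(3R)-7-(benzyloxy)chroman-3-yl]-2-methoxyphenyl}-2-[2-(benzyloxy)-4,5-dimethoxyphenyl]propane-1,3-diol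
Conditions: LiBH4, MeOH (1 equiv), THF, 0 °C
Reagents that add atoms: none
Why: LiBH4 reduction of the β-hydroxy imide at the exocyclic carbonyl is fast at 0 °C, which should forestall retro-aldol cleavage, and it gives the 1,3-diol with return of auxiliary 25.

Step 21
Reactants: 30 the 1,3-diol; 31 3-(benzyloxy)phenol
Product: 32 (1S,2R)-3-[3-(benzyloxy)phenoxy]-1-{4-(benzyloxy)-5-[(3R)-7-(benzyloxy)chroman-3-yl]-2-methoxyphenyl}-2-[2-(benzyloxy)-4,5-dimethoxyphenyl]propan-1-ol
Conditions: PPh3, DIAD, toluene, 0 °C → rt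
Reagents that add atoms: none
Why: Mitsunobu etherification: the unhindered primary hydroxyl should form the oxyphosphonium ion in preference to the secondary benzylic one, which is flanked by an ortho-substituted arene and a tertiary carbon, and the phenol is acidic enough to act as the pronucleophile.

Step 22
Reactants: 32 the 3-benzyloxyphenyl ether of the diarylpropanediol
Product: 33 (3R,4S)-7-(benzyloxy)-4-{4-(benzyloxy)-5-[(3R)-7-(benzyloxy)chroman-3-yl]-2-methoxyphenyl}-3-[2-(benzyloxy)-4,5-dimethoxyphenyl]chromane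
Conditions: BF3·OEt2 (0.2 equiv), 4 Å molecular sieves, CH2Cl2 (0.01 M), −78 → −20 °C
Reagents that add atoms: none
Why: The Lewis acid ionises the secondary carbinol of either epimer of 32 to a planar benzylic cation stabilised by the ortho-methoxy and para-benzyloxy groups of ring E, and this cation is captured by the carbon of the tethered 3-benzyloxyphenyl ether that lies ortho to the ether oxygen and para to the benzyloxy group; this is an intramolecular Friedel–Crafts alkylation, the established reaction type for cyclodehydration of benzylic alcohols onto aryl ethers to give trans-3,4-disubstituted chromans and 4-aryltetralins. Pyran ring C closes as a six-membered ring by attack of the arene π bond on the exocyclic cation through a chair-like array O1–C2–C3–C4–C4a–C8a (6-endo with respect to the arene bond, Baldwin terms fitting only loosely). The new C4 centre is controlled by the C3 centre from step 19: in the chair-like transition state ring B sits pseudo-equatorial and the small C3–H eclipses ring E on the cation, so the arene adds to the face that places the two aryl groups trans, giving (3R,4S). The step needs ring closure to outrun E1 loss of the C3 proton, which would lead to scrambling of C3 through the stilbene, and this is secured by the high nucleophilicity of the resorcinol diether carbon held six atoms away, by low temperature and by high dilution. It also needs 7- rather than 5-benzyloxy regiochemistry, which is secured by the crowding of the position between the two oxygens. C3 itself cannot ionise, since that would give an unstabilised secondary cation, so its configuration is carried through.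

Step 23
Reactants: 33 the tetra-O-benzyl ether
Product: 34 (3R,4S)-4-{4-hydroxy-5-[(3R)-7-hydroxychroman-3-yl]-2-methoxyphenyl}-3-(2-hydroxy-4,5-dimethoxyphenyl)chroman-7-ol (target)
Conditions: H2 (1 atm), 10% Pd/C, THF/MeOH, rt
Reagents that add atoms: none
Why: Catalytic hydrogenolysis cleaves the four aryl benzyl ethers, and no C–C bond, methyl ether or non-benzylic C–O bond of the chromans is affected, so all three stereocentres are retained.

**Compound list**
1 | 5-bromo-2-hydroxy-4-methoxybenzaldehyde | COc1cc(O)c(C=O)cc1Br | starting material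
2 | 2-(benzyloxy)-5-bromo-4-methoxybenzaldehyde | COc1cc(OCc2ccccc2)c(C=O)cc1Br | intermediate
3 | 1-(benzyloxy)-4-bromo-5-methoxy-2-(2-methoxyethenyl)benzene (E/Z mixture) | COC=Cc1cc(Br)c(OC)cc1OCc1ccccc1 | intermediate
4 | [2-(benzyloxy)-5-bromo-4-methoxyphenyl]acetaldehyde | O=CCc1cc(Br)c(OC)cc1OCc1ccccc1 | intermediate
5 | [2-(benzyloxy)-5-bromo-4-methoxyphenyl]acetic acid | OC(=O)Cc1cc(Br)c(OC)cc1OCc1ccccc1 | intermediate
6 | (R)-4-benzyl-2-oxazolidinone | O=C1N[C@H](Cc2ccccc2)CO1 | starting material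
7 | [2-(benzyloxy)-5-bromo-4-methoxyphenyl]acetic pivalic anhydride | CC(C)(C)C(=O)OC(=O)Cc1cc(Br)c(OC)cc1OCc1ccccc1 | intermediate (not isolated)
8 | (4R)-4-benzyl-3-{[2-(benzyloxy)-5-bromo-4-methoxyphenyl]acetyl}-1,3-oxazolidin-2-one | O=C(Cc1cc(Br)c(OC)cc1OCc1ccccc1)N1[C@H](Cc2ccccc2)COC1=O | intermediate
9 | 4-(benzyloxy)-2-hydroxybenzaldehyde | O=Cc1ccc(OCc2ccccc2)cc1O | starting material
10 | 4-(benzyloxy)-2-(methoxymethoxy)benzaldehyde | COCOc1cc(OCc2ccccc2)ccc1C=O | intermediate
11 | [4-(benzyloxy)-2-(methoxymethoxy)phenyl]methanol | COCOc1cc(OCc2ccccc2)ccc1CO | intermediate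
12 | 4-(benzyloxy)-1-(bromomethyl)-2-(methoxymethoxy)benzene | COCOc1cc(OCc2ccccc2)ccc1CBr | intermediate
13 | sodium (Z)-enolate of imide 8 | [Na+].[O-]/C(=C\c1cc(Br)c(OC)cc1OCc1ccccc1)N1[C@H](Cc2ccccc2)COC1=O | intermediate (not isolated)
14 | (4R)-4-benzyl-3-{(2R)-3-[4-(benzyloxy)-2-(methoxymethoxy)phenyl]-2-[2-(benzyloxy)-5-bromo-4-methoxyphenyl]propanoyl}-1,3-oxazolidin-2-one | O=C1OC[C@@H](Cc2ccccc2)N1C(=O)[C@H](Cc1ccc(OCc2ccccc2)cc1OCOC)c1cc(Br)c(OC)cc1OCc1ccccc1 | intermediate
15 | (2R)-3-[4-(benzyloxy)-2-(methoxymethoxy)phenyl]-2-[2-(benzyloxy)-5-bromo-4-methoxyphenyl]propan-1-ol | OC[C@H](Cc1ccc(OCc2ccccc2)cc1OCOC)c1cc(Br)c(OC)cc1OCc1ccccc1 | intermediate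
16 | 5-(benzyloxy)-2-{(2R)-2-[2-(benzyloxy)-5-bromo-4-methoxyphenyl]-3-hydroxypropyl}phenol | OC[C@H](Cc1ccc(OCc2ccccc2)cc1O)c1cc(Br)c(OC)cc1OCc1ccccc1 | intermediate
17 | (3R)-7-(benzyloxy)-3-[2-(benzyloxy)-5-bromo-4-methoxyphenyl]chromane | COc1cc(OCc2ccccc2)c([C@@H]2COc3cc(OCc4ccccc4)ccc3C2)cc1Br | intermediate
18 | {4-(benzyloxy)-5-[(3R)-7-(benzyloxy)chroman-3-yl]-2-methoxyphenyl}lithium | COc1cc(OCc2ccccc2)c([C@@H]2COc3cc(OCc4ccccc4)ccc3C2)cc1[Li] | intermediate (not isolated)
19 | 4-(benzyloxy)-5-[(3R)-7-(benzyloxy)chroman-3-yl]-2-methoxybenzaldehyde | COc1cc(OCc2ccccc2)c([C@@H]2COc3cc(OCc4ccccc4)ccc3C2)cc1C=O | intermediate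
20 | 2-hydroxy-4,5-dimethoxybenzaldehyde | COc1cc(O)c(C=O)cc1OC | starting material
21 | 2-(benzyloxy)-4,5-dimethoxybenzaldehyde | COc1cc(OCc2ccccc2)c(C=O)cc1OC | intermediate
22 | 1-(benzyloxy)-4,5-dimethoxy-2-(2-methoxyethenyl)benzene (E/Z mixture) | COC=Cc1cc(OC)c(OC)cc1OCc1ccccc1 | intermediate
23 | [2-(benzyloxy)-4,5-dimethoxyphenyl]acetaldehyde | O=CCc1cc(OC)c(OC)cc1OCc1ccccc1 | intermediate
24 | [2-(benzyloxy)-4,5-dimethoxyphenyl]acetic acid | OC(=O)Cc1cc(OC)c(OC)cc1OCc1ccccc1 | intermediate
25 | (S)-4-benzyl-2-oxazolidinone | O=C1N[C@@H](Cc2ccccc2)CO1 | starting material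
26 | [2-(benzyloxy)-4,5-dimethoxyphenyl]acetic pivalic anhydride | CC(C)(C)C(=O)OC(=O)Cc1cc(OC)c(OC)cc1OCc1ccccc1 | intermediate (not isolated)
27 | (4S)-4-benzyl-3-{[2-(benzyloxy)-4,5-dimethoxyphenyl]acetyl}-1,3-oxazolidin-2-one | O=C(Cc1cc(OC)c(OC)cc1OCc1ccccc1)N1[C@@H](Cc2ccccc2)COC1=O | intermediate
28 | (Z)-dibutylboron enolate of imide 27 | CCCCB(CCCC)O/C(=C\c1cc(OC)c(OC)cc1OCc1ccccc1)N1[C@@H](Cc2ccccc2)COC1=O | intermediate (not isolated)
29 | (4S)-4-benzyl-3-{(2S,3S)-3-{4-(benzyloxy)-5-[(3R)-7-(benzyloxy)chroman-3-yl]-2-methoxyphenyl}-2-[2-(benzyloxy)-4,5-dimethoxyphenyl]-3-hydroxypropanoyl}-1,3-oxazolidin-2-one | O=C1OC[C@H](Cc2ccccc2)N1C(=O)[C@@H](c1cc(OC)c(OC)cc1OCc1ccccc1)[C@H](O)c1cc([C@@H]2COc3cc(OCc4ccccc4)ccc3C2)c(OCc2ccccc2)cc1OC | intermediate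
30 | (1S,2R)-1-{4-(benzyloxy)-5-[(3R)-7-(benzyloxy)chroman-3-yl]-2-methoxyphenyl}-2-[2-(benzyloxy)-4,5-dimethoxyphenyl]propane-1,3-diol | OC[C@@H](c1cc(OC)c(OC)cc1OCc1ccccc1)[C@H](O)c1cc([C@@H]2COc3cc(OCc4ccccc4)ccc3C2)c(OCc2ccccc2)cc1OC | intermediate
31 | 3-(benzyloxy)phenol | Oc1cccc(OCc2ccccc2)c1 | starting material
32 | (1S,2R)-3-[3-(benzyloxy)phenoxy]-1-{4-(benzyloxy)-5-[(3R)-7-(benzyloxy)chroman-3-yl]-2-methoxyphenyl}-2-[2-(benzyloxy)-4,5-dimethoxyphenyl]propan-1-ol | COc1cc(OCc2ccccc2)c(cc1OC)[C@H](COc1cccc(OCc2ccccc2)c1)[C@H](O)c1cc([C@@H]2COc3cc(OCc4ccccc4)ccc3C2)c(OCc2ccccc2)cc1OC | intermediate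
33 | (3R,4S)-7-(benzyloxy)-4-{4-(benzyloxy)-5-[(3R)-7-(benzyloxy)chroman-3-yl]-2-methoxyphenyl}-3-[2-(benzyloxy)-4,5-dimethoxyphenyl]chromane | COc1cc(OCc2ccccc2)c(cc1OC)[C@@H]1COc2cc(OCc3ccccc3)ccc2[C@H]1c1cc([C@@H]2COc3cc(OCc4ccccc4)ccc3C2)c(OCc2ccccc2)cc1OC | intermediate
34 | (3R,4S)-4-{4-hydroxy-5-[(3R)-7-hydroxychroman-3-yl]-2-methoxyphenyl}-3-(2-hydroxy-4,5-dimethoxyphenyl)chroman-7-ol | COc1cc(O)c([C@@H]2COc3cc(O)ccc3[C@H]2c2cc([C@@H]3COc4cc(O)ccc4C3)c(O)cc2OC)cc1OC | target

**Step count**
Total: 23 steps. Longest linear sequence: 15 steps (steps 1–5, 9–13, 19–23).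

**Steps most likely to fail**

Step 22 (Friedel–Crafts closure). The cation may lose the C3 proton to give the conjugated stilbene faster than it cyclises, and reprotonation of that alkene would erase the C3 configuration. The ortho-benzyloxy oxygen of ring B may also capture the cation with loss of a benzyl group. The fallback sets out from diol 30 and uses a sulfide as a latent cation that is released without protic acid. Treatment of 30 with an excess of thiophenol and ZnI2 in CH2Cl2 at 0 °C exchanges the benzylic hydroxyl for sulfur, the soft external nucleophile capturing the cation, and should give the phenylsulfanyl alcohol F1. Mitsunobu etherification of its only remaining hydroxyl with 31 (PPh3, DIAD) should give the phenylsulfanyl aryl ether F2. Thiophilic activation with AgOSO2CF3 in the presence of 2,6-di-tert-butyl-4-methylpyridine (CH2Cl2, −40 °C) then generates the same cation under proton-free conditions, so that any alkene formed cannot re-enter and scramble C3, and ring closure returns to the route at 33.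

Step 21 (Mitsunobu etherification of the diol). The easily ionised secondary benzylic hydroxyl may be activated in competition with the primary one, leading to elimination, aryl ether formation at the wrong carbon or oxetane formation. The fallback sets out from aldol adduct 29 and masks the secondary hydroxyl before the auxiliary is removed. Silylation with tert-butyldimethylsilyl triflate and 2,6-lutidine (CH2Cl2, −78 °C) should give the silyl ether imide F3. LiBH4 reduction should give the mono-protected diol F4, and Mitsunobu etherification with 31 should give the silylated aryl ether F5. Bu4NF in THF removes the silyl group and returns to the route at 32.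

Step 9 (enolate benzylation). Bromide 12 may self-condense or decompose, and C-alkylation of the hindered, stabilised arylacetyl enolate may be sluggish, so conversion may be poor. The fallback replaces the alkylation by an aldol addition followed by deoxygenation; it sets out from acid 5 and aldehyde 10. Acid 5 is attached to the (S)-auxiliary 25 under the conditions of step 5 to give the (S)-imide F6. Its boron enolate (n-Bu2BOSO2CF3, i-Pr2NEt) adds to 10 in an Evans syn-aldol to give the aldol adduct F7; because aldol and alkylation use opposite enolate faces, the (S)-auxiliary gives the same α-configuration as the (R)-auxiliary in step 9. LiBH4 reduction gives the diol F8, and ionic hydrogenation of its benzylic hydroxyl (Et3SiH, BF3·OEt2, CH2Cl2, −78 °C) returns to the route at 15.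

**Further compounds**
F1 | step 22 | (2R)-3-{4-(benzyloxy)-5-[(3R)-7-(benzyloxy)chroman-3-yl]-2-methoxyphenyl}-2-[2-(benzyloxy)-4,5-dimethoxyphenyl]-3-(phenylsulfanyl)propan-1-ol (sulfide epimers) | OC[C@@H](c1cc(OC)c(OC)cc1OCc1ccccc1)C(Sc1ccccc1)c1cc([C@@H]2COc3cc(OCc4ccccc4)ccc3C2)c(OCc2ccccc2)cc1OC
F2 | step 22 | 3-(benzyloxy)phenyl ether of F1 at the primary oxygen | COc1cc(OCc2ccccc2)c(cc1OC)[C@H](COc1cccc(OCc2ccccc2)c1)C(Sc1ccccc1)c1cc([C@@H]2COc3cc(OCc4ccccc4)ccc3C2)c(OCc2ccccc2)cc1OC
F3 | step 21 | tert-butyldimethylsilyl ether of aldol adduct 29 | O=C1OC[C@H](Cc2ccccc2)N1C(=O)[C@@H](c1cc(OC)c(OC)cc1OCc1ccccc1)[C@H](O[Si](C)(C)C(C)(C)C)c1cc([C@@H]2COc3cc(OCc4ccccc4)ccc3C2)c(OCc2ccccc2)cc1OC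
F4 | step 21 | diol 30 silylated at the secondary oxygen | OC[C@@H](c1cc(OC)c(OC)cc1OCc1ccccc1)[C@H](O[Si](C)(C)C(C)(C)C)c1cc([C@@H]2COc3cc(OCc4ccccc4)ccc3C2)c(OCc2ccccc2)cc1OC
F5 | step 21 | tert-butyldimethylsilyl ether of carbinol 32 | COc1cc(OCc2ccccc2)c(cc1OC)[C@H](COc1cccc(OCc2ccccc2)c1)[C@H](O[Si](C)(C)C(C)(C)C)c1cc([C@@H]2COc3cc(OCc4ccccc4)ccc3C2)c(OCc2ccccc2)cc1OC
F6 | step 9 | (4S)-4-benzyl-3-{[2-(benzyloxy)-5-bromo-4-methoxyphenyl]acetyl}-1,3-oxazolidin-2-one | O=C(Cc1cc(Br)c(OC)cc1OCc1ccccc1)N1[C@@H](Cc2ccccc2)COC1=O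
F7 | step 9 | (4S)-4-benzyl-3-{(2S,3S)-3-[4-(benzyloxy)-2-(methoxymethoxy)phenyl]-2-[2-(benzyloxy)-5-bromo-4-methoxyphenyl]-3-hydroxypropanoyl}-1,3-oxazolidin-2-one | O=C1OC[C@H](Cc2ccccc2)N1C(=O)[C@@H](c1cc(Br)c(OC)cc1OCc1ccccc1)[C@H](O)c1ccc(OCc2ccccc2)cc1OCOC
F8 | step 9 | (1S,2R)-1-[4-(benzyloxy)-2-(methoxymethoxy)phenyl]-2-[2-(benzyloxy)-5-bromo-4-methoxyphenyl]propane-1,3-diol | OC[C@@H](c1cc(Br)c(OC)cc1OCc1ccccc1)[C@H](O)c1ccc(OCc2ccccc2)cc1OCOC
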